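**Strategy.** Everything rests on cutting C8–C9 of the seven-membered ring (ring atoms C1, C2, C6, C7, C8, C9, C10; five-membered ring C2, C3, C4, C5, C6). One CrCl2-mediated intramolecular allylation of a C8 aldehyde closes that ring, sets C8 and leaves a C10 exocyclic methylene homoallylic to the new hydroxyl. It exploits the cis-1,3 relation of the C8 and C10 oxygens on the seven-membered ring: the C8 hydroxyl later steers oxygen onto C10, and the C10 hydroxyl then steers the C3–C4 epoxide. The precursor is a trans-3,4-disubstituted 1-methylcyclopentene with a 2-(bromomethyl)allyl arm on C2 and an α-isopropyl acetaldehyde arm on C6.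

Key step: step 9

Assumption: atom labels follow the target (seven-membered ring C1H2–C2H–C6H–C7H(iPr)–C8H(O)–C9H2–C10(Me)(OH), five-membered ring C2–C3H–C4(Me)–C5H2–C6) and are kept for every intermediate; commercial (4R)-4-(tert-butyldimethylsilyloxy)cyclopent-2-en-1-one (3) is taken as enantiopure and is the only source of absolute configuration.

**Step 1**
Reactants: 1 tert-butyl 3-methylbutanoate
Product: 2 [(1-tert-butoxy-3-methylbut-1-en-1-yl)oxy]trimethylsilane (ketene silyl acetal, E/Z mixture)
Conditions: LDA, THF, −78 °C; then Me3SiCl, −78 °C to rt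
Reagents that add atoms: chlorotrimethylsilane, C[Si](C)(C)Cl
Why: Kinetic deprotonation of the ester and O-silylation of the lithium enolate is the standard ketene silyl acetal synthesis, and the double-bond geometry is irrelevant because C7 is corrected in step 4.

**Step 2**
Reactants: 2 [(1-tert-butoxy-3-methylbut-1-en-1-yl)oxy]trimethylsilane; 3 (4R)-4-(tert-butyldimethylsilyloxy)cyclopent-2-en-1-one
Product: 6 tert-butyl 3-methyl-2-[(1R)-4-oxocyclopent-2-en-1-yl]butanoate (both C7 epimers), via trimethylsilyl enol ether 4 (not isolated), via silyloxy ketone 5 (not isolated)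
Conditions: Sc(OTf)3 (5 mol %), CH2Cl2, −78 °C; 1 M HCl, THF, 0 °C; then DBU, CH2Cl2, 0 °C to rt
Reagents that add atoms: none
Why: A Lewis-acid-catalysed Mukaiyama–Michael addition places the ketene acetal on the enone β-carbon anti to the silyloxy group, which fixes C6 as R while C7 stays a mixture, and hydrolysis of the enol ether followed by E1cB loss of the silanol transposes the enone to the 4-substituted cyclopentenone under conditions mild enough to leave the γ-stereocentre C6 alone.

**Step 3**
Reactants: 6 tert-butyl 3-methyl-2-[(1R)-4-oxocyclopent-2-en-1-yl]butanoate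
Product: 7 tert-butyl 2-[(1R)-4-hydroxy-4-methylcyclopent-2-en-1-yl]-3-methylbutanoate (mixture at C4 and C7)
Conditions: MeLi, CeCl3, THF, −78 °C; aq. NH4Cl
Reagents that add atoms: methyllithium, [Li]C
Why: The organocerium reagent adds 1,2 to the enone carbonyl without enolising it or touching the tert-butyl ester (organocerium carbonyl addition), and the configuration of the new carbinol carbon C4 is of no consequence because step 4 ionises it.

**Step 4**
Reactants: 7 tert-butyl 2-[(1R)-4-hydroxy-4-methylcyclopent-2-en-1-yl]-3-methylbutanoate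
Product: 9 (3S,3aS,6aR)-5-methyl-3-(propan-2-yl)-3,3a,4,6a-tetrahydro-2H-cyclopenta[b]furan-2-one (cis-fused allylic lactone, oxygen on C2, isopropyl on the convex face), via lactone epimer mixture 8 (not isolated)
Conditions: TFA (3 equiv), CH2Cl2, −20 to 0 °C; evaporate; then KOt-Bu (0.2 equiv), t-BuOH–THF, rt
Reagents that add atoms: none
Why: Acid ionises the tertiary allylic alcohol to the C2–C3–C4 allyl cation, which the ester carbonyl can only capture at C2 on its own face with loss of the tert-butyl group (cationic allylic lactonisation), so all C4 epimers converge on the cis-fused γ-lactone, and catalytic base then equilibrates C7 through the lactone enolate to the epimer with isopropyl on the convex face, which is 7S.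

**Step 5**
Reactants: 9 (3S,3aS,6aR)-5-methyl-3-(propan-2-yl)-3,3a,4,6a-tetrahydro-2H-cyclopenta[b]furan-2-one; 10 [2-(chloromethyl)prop-2-en-1-yl]trimethylsilane
Product: 12 (2S)-3-methyl-2-[(1R,5S)-3-methyl-5-{2-[(trimethylsilyl)methyl]prop-2-en-1-yl}cyclopent-3-en-1-yl]butanoic acid, via allylmagnesium chloride 11 (not isolated)
Conditions: 10, Mg, THF, 0 °C; CuI (0.5 equiv per Grignard), THF, −78 °C; then 9, −78 to −30 °C; aq. NH4Cl, citric acid
Reagents that add atoms: none
Why: Copper-mediated allylic substitution opens the allylic lactone anti to the departing carboxylate, and bond formation at the secondary terminus C2 in preference to the methyl-bearing C4 gives the trans C2/C6 arrangement (2S) with the C3=C4 alkene in place; both termini of the allyl nucleophile are CH2, so only one arm constitution can form.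

**Step 6**
Reactants: 12 (2S)-3-methyl-2-[(1R,5S)-3-methyl-5-{2-[(trimethylsilyl)methyl]prop-2-en-1-yl}cyclopent-3-en-1-yl]butanoic acid
Product: 13 (2S)-3-methyl-2-[(1R,5S)-3-methyl-5-{2-[(trimethylsilyl)methyl]prop-2-en-1-yl}cyclopent-3-en-1-yl]butan-1-ol
Conditions: LiAlH4, THF, 0 °C to reflux; H2O work-up
Reagents that add atoms: none
Why: Hydride reduction of the carboxylic acid gives the primary alcohol and leaves the allylsilane, both alkenes and the C7 stereocentre untouched.

**Step 7**
Reactants: 13 (2S)-3-methyl-2-[(1R,5S)-3-methyl-5-{2-[(trimethylsilyl)methyl]prop-2-en-1-yl}cyclopent-3-en-1-yl]butan-1-ol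
Product: 14 (2S)-3-methyl-2-[(1R,5S)-3-methyl-5-{2-[(trimethylsilyl)methyl]prop-2-en-1-yl}cyclopent-3-en-1-yl]butanal
Conditions: DMP, CH2Cl2, 0 °C to rt
Reagents that add atoms: none
Why: Dess–Martin oxidation gives the aldehyde under near-neutral conditions that neither epimerise C7 nor protodesilylate the allylsilane.

**Step 8**
Reactants: 14 (2S)-3-methyl-2-[(1R,5S)-3-methyl-5-{2-[(trimethylsilyl)methyl]prop-2-en-1-yl}cyclopent-3-en-1-yl]butanal
Product: 15 (2S)-2-[(1R,5S)-5-[2-(bromomethyl)prop-2-en-1-yl]-3-methylcyclopent-3-en-1-yl]-3-methylbutanal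
Conditions: NBS (1.05 equiv), propylene oxide, CH2Cl2, −78 °C, dark
Reagents that add atoms: N-bromosuccinimide, O=C1CCC(=O)N1Br
Why: Electrophilic bromodesilylation of the allylsilane, by far the most nucleophilic alkene present, gives the allylic bromide, and since both allyl termini are CH2 the allylic transposition changes nothing.

**Step 9**
Reactants: 15 (2S)-2-[(1R,5S)-5-[2-(bromomethyl)prop-2-en-1-yl]-3-methylcyclopent-3-en-1-yl]-3-methylbutanal
Product: 16 (3aR,4S,5R,8aS)-2-methyl-7-methylidene-4-(propan-2-yl)-3,3a,4,5,6,7,8,8a-octahydroazulen-5-ol (local labels 2S,6R,7S,8R; C8 hydroxyl cis to C7 isopropyl, trans ring fusion)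
Conditions: CrCl2 (6 equiv), THF, rt, slow addition of 15 to 0.005 M; aq. NH4Cl
Reagents that add atoms: none
Why: Two one-electron transfers from two equivalents of divalent chromium turn the allylic bromide into a trivalent allylchromium species that ignores the trisubstituted alkene and adds only to the aldehyde, which is an intramolecular Nozaki–Hiyama allylation. The new C8–C9 bond closes the seven-membered ring C1–C2–C6–C7–C8–C9–C10 by attack of an allyl terminus on the exocyclic carbonyl group (7-exo-trig), and because both termini are CH2 only one constitution can form. C8 is set in a closed chair-like six-membered transition state (Cr, O, C8, C9, C10, CH2) that bridges C8 and C10 of the forming ring, so the C8–O bond must be pseudo-axial on that ring while the C7 isopropyl group stays pseudo-equatorial, which places the hydroxyl cis to isopropyl (8R). The step needs chemoselectivity for the aldehyde, ring closure over intermolecular coupling and the correct aldehyde face; the first is inherent to organochromium reagents, the second is secured by slow addition at high dilution and by the trans arms on C2 and C6 that hold the reacting ends close, and the third by the C7 stereocentre inside the bicyclic transition state.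

**Step 10**
Reactants: 16 (3aR,4S,5R,8aS)-2-methyl-7-methylidene-4-(propan-2-yl)-3,3a,4,5,6,7,8,8a-octahydroazulen-5-ol
Product: 17 C10 spiro-epoxide of 16, epoxide oxygen cis to the C8 hydroxyl (local labels 2S,6R,7S,8R,10R)
Conditions: VO(acac)2 (5 mol %), t-BuOOH (decane), CH2Cl2, 0 °C to rt
Reagents that add atoms: tert-butyl hydroperoxide, CC(C)(C)OO
Why: Hydroxyl-directed vanadium-catalysed epoxidation delivers oxygen from the vanadate ester of the pseudo-axial C8 hydroxyl to the homoallylic C10 methylene on the hydroxyl face, which sets C10 with its oxygen cis to the C8 oxygen, while the remote C3=C4 alkene has no directing group within reach.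

**Step 11**
Reactants: 17 C10 spiro-epoxide of 16
Product: 18 (3aR,4S,5R,7R,8aS)-2,7-dimethyl-4-(propan-2-yl)-3,3a,4,5,6,7,8,8a-octahydroazulene-5,7-diol (cis-1,3-diol at C8 and C10)
Conditions: LiAlH4, THF, 0 °C to rt; H2O work-up
Reagents that add atoms: none
Why: Hydride opens the 1,1-disubstituted epoxide at its unhindered CH2 terminus (SN2 epoxide reduction), so the C10–O bond and its configuration are kept and the CH2 becomes the C10 methyl group.

**Step 12**
Reactants: 19 3-hydroxy-4-methoxybenzoic acid (isovanillic acid)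
Product: 21 3-(tert-butyldimethylsilyloxy)-4-methoxybenzoic acid, via bis-silylated acid 20 (not isolated)
Conditions: TBSCl (2.2 equiv), imidazole, DMF, rt; then AcOH–THF–H2O, rt
Reagents that add atoms: tert-butyldimethylsilyl chloride, CC(C)(C)[Si](C)(C)Cl
Why: Silylation of both acidic groups followed by selective hydrolysis of the labile silyl ester leaves the phenol masked as its silyl ether (standard hydroxy-acid protection).

**Step 13**
Reactants: 18 (3aR,4S,5R,7R,8aS)-2,7-dimethyl-4-(propan-2-yl)-3,3a,4,5,6,7,8,8a-octahydroazulene-5,7-diol; 21 3-(tert-butyldimethylsilyloxy)-4-methoxybenzoic acid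
Product: 22 C8 3-(tert-butyldimethylsilyloxy)-4-methoxybenzoate of diol 18 (local labels 2S,6R,7S,8R,10R; C10 hydroxyl free)
Conditions: DCC, DMAP, CH2Cl2, rt
Reagents that add atoms: none
Why: Steglich esterification acylates the secondary C8 hydroxyl, the tertiary C10 hydroxyl being inert under these conditions, and no stereocentre is touched.

**Step 14**
Reactants: 22 C8 3-(tert-butyldimethylsilyloxy)-4-methoxybenzoate of diol 18
Product: 23 C3–C4 epoxide of 22 with the epoxide oxygen on the face of the C10 hydroxyl and H6 (local labels 2S,3S,4R,6R,7S,8R,10R)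
Conditions: VO(acac)2 (10 mol %), t-BuOOH (decane), toluene, 40 °C
Reagents that add atoms: tert-butyl hydroperoxide, CC(C)(C)OO
Why: The tertiary C10 hydroxyl, bishomoallylic to C3=C4 and on the same face as C1, binds vanadium and delivers the peroxide oxygen to that face of the cyclopentene (hydroxyl-directed epoxidation), which sets C3 and C4 together with the epoxide cis to the C10 hydroxyl.

**Step 15**
Reactants: 23 C3–C4 epoxide of 22
Product: 24 CNP0106636.1 (target; local labels 2S,3S,4R,6R,7S,8R,10R)
Conditions: TBAF, AcOH, THF, 0 °C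
Reagents that add atoms: none
Why: Fluoride cleaves the aryl silyl ether rapidly under acetic acid buffering (desilylation), conditions that leave the benzoate ester, the epoxide and the tertiary alcohol untouched.

**Compound list**

1 | tert-butyl 3-methylbutanoate | CC(C)CC(=O)OC(C)(C)C | starting material
2 | [(1-tert-butoxy-3-methylbut-1-en-1-yl)oxy]trimethylsilane (E/Z mixture) | CC(C)C=C(OC(C)(C)C)O[Si](C)(C)C | intermediate
3 | (4R)-4-(tert-butyldimethylsilyloxy)cyclopent-2-en-1-one | O=C1C=C[C@H](O[Si](C)(C)C(C)(C)C)C1 | starting material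
4 | tert-butyl 2-[(1S,5R)-5-(tert-butyldimethylsilyloxy)-3-(trimethylsilyloxy)cyclopent-2-en-1-yl]-3-methylbutanoate (C7 epimers) | C[Si](C)(C)OC1=C[C@@H](C(C(C)C)C(=O)OC(C)(C)C)[C@H](O[Si](C)(C)C(C)(C)C)C1 | intermediate
5 | tert-butyl 2-[(1S,2R)-2-(tert-butyldimethylsilyloxy)-4-oxocyclopentyl]-3-methylbutanoate (C7 epimers) | O=C1C[C@@H](C(C(C)C)C(=O)OC(C)(C)C)[C@H](O[Si](C)(C)C(C)(C)C)C1 | intermediate
6 | tert-butyl 3-methyl-2-[(1R)-4-oxocyclopent-2-en-1-yl]butanoate (C7 epimers) | O=C1C=C[C@H](C(C(C)C)C(=O)OC(C)(C)C)C1 | intermediate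
7 | tert-butyl 2-[(1R)-4-hydroxy-4-methylcyclopent-2-en-1-yl]-3-methylbutanoate (C4 and C7 epimers) | CC1(O)C=C[C@H](C(C(C)C)C(=O)OC(C)(C)C)C1 | intermediate
8 | (3aS,6aR)-5-methyl-3-(propan-2-yl)-3,3a,4,6a-tetrahydro-2H-cyclopenta[b]furan-2-one (C7 epimers) | CC(C)C1C(=O)O[C@H]2C=C(C)C[C@@H]12 | intermediate
9 | (3S,3aS,6aR)-5-methyl-3-(propan-2-yl)-3,3a,4,6a-tetrahydro-2H-cyclopenta[b]furan-2-one | CC(C)[C@@H]1C(=O)O[C@H]2C=C(C)C[C@@H]12 | intermediate
10 | [2-(chloromethyl)prop-2-en-1-yl]trimethylsilane | C=C(CCl)C[Si](C)(C)C | starting material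
11 | chloro{2-[(trimethylsilyl)methyl]prop-2-en-1-yl}magnesium | C=C(C[Mg]Cl)C[Si](C)(C)C | intermediate
12 | (2S)-3-methyl-2-[(1R,5S)-3-methyl-5-{2-[(trimethylsilyl)methyl]prop-2-en-1-yl}cyclopent-3-en-1-yl]butanoic acid | OC(=O)[C@@H](C(C)C)[C@@H]1CC(C)=C[C@H]1CC(=C)C[Si](C)(C)C | intermediate
13 | (2S)-3-methyl-2-[(1R,5S)-3-methyl-5-{2-[(trimethylsilyl)methyl]prop-2-en-1-yl}cyclopent-3-en-1-yl]butan-1-ol | OC[C@@H](C(C)C)[C@@H]1CC(C)=C[C@H]1CC(=C)C[Si](C)(C)C | intermediate
14 | (2S)-3-methyl-2-[(1R,5S)-3-methyl-5-{2-[(trimethylsilyl)methyl]prop-2-en-1-yl}cyclopent-3-en-1-yl]butanal | O=C[C@@H](C(C)C)[C@@H]1CC(C)=C[C@H]1CC(=C)C[Si](C)(C)C | intermediate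
15 | (2S)-2-[(1R,5S)-5-[2-(bromomethyl)prop-2-en-1-yl]-3-methylcyclopent-3-en-1-yl]-3-methylbutanal (key-step precursor) | O=C[C@@H](C(C)C)[C@@H]1CC(C)=C[C@H]1CC(=C)CBr | intermediate
16 | (3aR,4S,5R,8aS)-2-methyl-7-methylidene-4-(propan-2-yl)-3,3a,4,5,6,7,8,8a-octahydroazulen-5-ol (key-step product) | O[C@@H]1CC(=C)C[C@H]2[C@@H](CC(C)=C2)[C@@H]1C(C)C | intermediate
17 | C10 spiro-epoxide of 16, epoxide oxygen cis to the C8 hydroxyl (10R) | O[C@@H]1C[C@@]2(CO2)C[C@H]3[C@@H](CC(C)=C3)[C@@H]1C(C)C | intermediate
18 | (3aR,4S,5R,7R,8aS)-2,7-dimethyl-4-(propan-2-yl)-3,3a,4,5,6,7,8,8a-octahydroazulene-5,7-diol | O[C@@H]1C[C@](C)(O)C[C@H]2[C@@H](CC(C)=C2)[C@@H]1C(C)C | intermediate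
19 | 3-hydroxy-4-methoxybenzoic acid (isovanillic acid) | COc1ccc(C(=O)O)cc1O | starting material
20 | tert-butyldimethylsilyl 3-(tert-butyldimethylsilyloxy)-4-methoxybenzoate | COc1ccc(C(=O)O[Si](C)(C)C(C)(C)C)cc1O[Si](C)(C)C(C)(C)C | intermediate
21 | 3-(tert-butyldimethylsilyloxy)-4-methoxybenzoic acid | COc1ccc(C(=O)O)cc1O[Si](C)(C)C(C)(C)C | intermediate
22 | C8 3-(tert-butyldimethylsilyloxy)-4-methoxybenzoate of 18 (2S,6R,7S,8R,10R) | COc1ccc(C(=O)O[C@@H]2C[C@](C)(O)C[C@H]3[C@@H](CC(C)=C3)[C@@H]2C(C)C)cc1O[Si](C)(C)C(C)(C)C | intermediate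
23 | C3–C4 epoxide of 22, epoxide cis to the C10 hydroxyl (2S,3S,4R,6R,7S,8R,10R) | COc1ccc(C(=O)O[C@@H]2C[C@](C)(O)C[C@H]3[C@@H](C[C@@]4(C)O[C@@H]34)[C@@H]2C(C)C)cc1O[Si](C)(C)C(C)(C)C | intermediate
24 | CNP0106636.1, the C8 isovanillate (2S,3S,4R,6R,7S,8R,10R) | COc1ccc(C(=O)O[C@@H]2C[C@](C)(O)C[C@H]3[C@@H](C[C@@]4(C)O[C@@H]34)[C@@H]2C(C)C)cc1O | target

**Totals**

Total step count: 15. Longest linear sequence: 14 steps (1 to 24 through steps 1–11 and 13–15); step 12 is a one-step side branch.

**Steps most likely to fail**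

1. Step 9 (ring closure). An open transition state may compete with the chelated chair and erode facial control at C8, and intermolecular coupling may compete with seven-membered ring closure. The fallback sets out from 14 and returns at 16. Aldehyde 14 is closed by a Lewis-acid-promoted intramolecular Hosomi–Sakurai reaction (BF3·OEt2, CH2Cl2, −78 °C), which needs neither the bromide nor chromium. Its open transition state is expected to favour the C8 epimer, (3aR,4S,5S,8aS)-2-methyl-7-methylidene-4-(propan-2-yl)-3,3a,4,5,6,7,8,8a-octahydroazulen-5-ol F1. The carbinol mixture is oxidised with DMP to (3aR,4S,8aS)-2-methyl-7-methylidene-4-(propan-2-yl)-3,3a,6,7,8,8a-hexahydroazulen-5(4H)-one F2. Reduction with L-Selectride (THF, −78 °C), hydride arriving anti to the C7 isopropyl group, should then give 16.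

2. Step 5 (copper-mediated opening of lactone 9). The allylcopper species may lose regiocontrol and attack the methyl-bearing C4 terminus, or the allylmagnesium reagent may add directly to the lactone carbonyl. The fallback sets out from 9 and returns at 12. The lactone is ionised with BF3·OEt2 in CH2Cl2 at −78 °C in the presence of (2-methylidenepropane-1,3-diyl)bis(trimethylsilane). The allylsilane should attack the less substituted terminus C2 of the allyl cation on the face away from the tethered carboxylate (Hosomi–Sakurai-type allylic substitution), and aqueous work-up gives 12 directly. This fallback makes no new compound (F0).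

3. Step 14 (second directed epoxidation). Direction by the tertiary, bishomoallylic C10 hydroxyl may be too weak, leading to slow oxidation or to oxygen delivery from the opposite face. The fallback sets out from 22 and returns at 23. NBS in aqueous DME at 0 °C forms the bromonium ion on the less hindered face (that of H2), and water opens it at the tertiary C4 from the other side to give the trans-bromohydrin (C3 bromine on the H2 face, C4 hydroxyl on the H6 face) F3. DBU in CH2Cl2 then closes the epoxide with inversion at C3, which puts the epoxide oxygen on the face required for 23.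

**Further compounds**

F1 | step 9 | (3aR,4S,5S,8aS)-2-methyl-7-methylidene-4-(propan-2-yl)-3,3a,4,5,6,7,8,8a-octahydroazulen-5-ol | O[C@H]1CC(=C)C[C@H]2[C@@H](CC(C)=C2)[C@@H]1C(C)C
F2 | step 9 | (3aR,4S,8aS)-2-methyl-7-methylidene-4-(propan-2-yl)-3,3a,6,7,8,8a-hexahydroazulen-5(4H)-one | O=C1CC(=C)C[C@H]2[C@@H](CC(C)=C2)[C@@H]1C(C)C
F0 | step 5 | none | none
F3 | step 14 | trans-bromohydrin of 22 (3R,4R: C3 bromine on the H2 face, C4 hydroxyl on the H6 face) | COc1ccc(C(=O)O[C@@H]2C[C@](C)(O)C[C@H]3[C@@H](C[C@@](C)(O)[C@@H]3Br)[C@@H]2C(C)C)cc1O[Si](C)(C)C(C)(C)C
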